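Late in Thursday's flask, target still arrives through intermediate C and intermediate D, so this bench note counts turnovers of the passage from one to the other.

    intermediate C → intermediate D (k1 = 0.00173 s⁻¹)
    starting material + protic impurity → quenched substrate (k2 = 639 L mol⁻¹ s⁻¹)
    starting material + reagent → intermediate A (k3 = 7.71 L mol⁻¹ s⁻¹)
    reagent + intermediate A → intermediate C (k4 = 2.05 L mol⁻¹ s⁻¹)
    intermediate D → target (k5 = 0.0118 s⁻¹)
    starting material + intermediate B → side product (k6 = 2.03 L mol⁻¹ s⁻¹)
    intermediate A ⇌ intermediate B (K7 = 0.53, k7 = 0.0580 s⁻¹)

the same everywhere: protic impurity 0.0400 mM; time 15 min

| flask | starting material | reagent | remark |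
|---|---|---|---|
| Tuesday's | 0.0020 M | 4.00 mM (fed, over 12 min) | all else is in the flask from the start; the feed brings no volume worth counting |
| Thursday's | 0.0020 M | 4.00 mM | everything together at the start |
| Monday's | 0.0020 M (fed, over 12 min) | 4.00 mM | all else is in the flask from the start; the feed brings no volume worth counting |

- a species is counted by the starting material in it: one side product counts as two
- run time (Tuesday's): 15 min

- the flask with the highest amount of target, in percent of the starting material charged ("all alike" if they lie within 1.5 percentage points) (Tuesday's / Thursday's / Monday's / all alike)
- final target, as a percentage of the starting material charged, in Tuesday's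
- final target, as a percentage of the starting material charged, in Thursday's
- final target, as a percentage of the starting material charged, in Monday's

**In the flask.** In Thursday's flask, starting material goes to intermediate A with a half-life of 0.37 min, much shorter than the run. The charge therefore soon stands as a pool of intermediate A and intermediate B. Their exchange at 0.0580 s⁻¹ is faster than the pool's drain constant 0.00268 s⁻¹, so [intermediate B] stays at 0.53 of [intermediate A]. This reckoning sets the reagent left, 2.00 mM, equal to the pool, which gives the pool a second-order half-life of 6.22 min. For Thursday's flask, it then puts 70.7% of the pool past intermediate A by 15 min.

**On arrival.** The portion that reaches intermediate C at that half-life, once the lifetime of intermediate D is taken off, has had 0.765 lifetimes of intermediate C: the turnover count. Thursday's target at the asked time then reckons to 37.8%. This reckoning stops at Thursday's flask and does not reach the fed flasks.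

**Not to touch.** Thursday's flask should not be judged at 15 min as finished, since the count is below one.

**The forecast.** It names Thursday's, with 14.5% for Tuesday's, 37.5% for Thursday's and 24% for Monday's, on the ground that “the slow steps set the yield”.

**The result.** Thursday's leads with 38.5%, against 23.3% for Monday's and 13.8% for Tuesday's, and the forecast holds. Left ten times as long, Thursday's flask reaches 92.0%. A count of 0.765 reckons 46.5% of the portion taken above to be still short of target, so 38.5% reads as a stage of Thursday's run and not as its ceiling.

**Later reading.** Thursday's flask read at 40 min has a count of 3.36, and the same reckoning gives 83.5%. The computed target is 77.4%, below the reckoning.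

The constants used here come from no measurement; the run is a simulation.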